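(Readings and results are calculated with constants of no real substance.)

A flask cannot turn more starting material than it was charged with, yet a straight line from the earlier runs promised exactly that for Friday's.

| flask | starting material | reagent | temperature | remark | time |
|---|---|---|---|---|---|
| gamma | 1.5 M | 1.1 M | 88 °C | run made earlier |  |
| delta | 1.5 M | 1.1 M | 104 °C | run made earlier |  |
| Tuesday's | 1.5 M | 2.25 M |  | at 110 °C until 4.0 min, from then on at 80 °C | 8.0 min |
| Saturday's | 1.5 M | 2.25 M | 80 °C |  | 8.0 min |
| Friday's | 1.5 M | 2.25 M | 110 °C |  | 8.0 min |

gamma run (percent of the starting material charged)

| time / min | mono adduct / % |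
|---|---|
| 1.33 | 3.1 |
| 2.50 | 6.3 |
| 4.00 | 8.2 |
| 5.00 | 10.0 |
| 6.00 | 12.1 |

delta run (percent of the starting material charged)

| time / s | mono adduct / % |
|---|---|
| 25.0 | 3.6 |
| 50.0 | 6.2 |
| 80.0 | 7.9 |
| 90.0 | 9.4 |
| 120 | 12.6 |

(standard deviation of a reading: 0.5 percentage points)

1. the best flask by amount of mono adduct, in percent of the starting material charged; "all alike" if 1.5 percentage points covers them all (Tuesday's / Saturday's / Friday's / all alike)
2. amount of mono adduct at the end, in percent of the starting material charged, Tuesday's
3. amount of mono adduct at the end, in percent of the starting material charged, Saturday's
4. amount of mono adduct at the end, in percent of the starting material charged, Friday's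



Both runs rose nearly straight. Both held c(reagent) at 1.1 M, so they could not show the order in reagent, and I assumed it was first. I divided each last reading by its time and by c(reagent):

gamma: 0.0183 /M/min

delta: 0.0573 /M/min

These carry the scatter of the readings. I carried their trend with temperature, taking the logarithm as straight, out to the two flask temperatures:

at 110 °C: 0.0878 /M/min

at 80 °C: 0.0104 /M/min

I called this the turnover constant, the fraction of starting material turned per minute per molar of reagent; the usual name is the second-order rate constant.

Multiplied by 2.25 M and 8.0 min, the hot value gave 158 % of the charge. That was the impossible number. But the line held c(reagent) and c(starting material) at their starting values, and both fall as the flask turns. So I integrated, with E = exp(k (c(reagent) − c(starting material)) t):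

E = 1.69

turned share = c(reagent)(E − 1) / (c(reagent) E − c(starting material)) = 67.5 %

The same formula gave Saturday's 16.2 %. Tuesday's starts as Friday's does and cools at 4.0 min, so I placed it between them. These are my estimates of the share of starting material turned, not of the mono adduct.

The forecast named Friday's best, with 54 % for Tuesday's, 18 % for Saturday's and 69 % for Friday's, and noted that “any second addition consuming mono adduct is invisible”.

Friday's gave 46.9 % of mono adduct, the most of the flasks, with Tuesday's at 42.4 % and Saturday's at 18.9 %.

    starting material + reagent → mono adduct + released group (k = 0.00160 /M/s, Ea = 75.0 kJ/mol)
    reagent + mono adduct → double product + released group (k = 9.10 × 10⁻⁴ /M/s, Ea = 97.0 kJ/mol)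
    (constants at 110 °C)

In Friday's, 67.1 % of the starting material was converted, against my 67.5 %, and the double product held 20.2 %. I used the turnover constant once more on the neighbour of Friday's charged with 1.3 M of reagent, less than its starting material. The formula gave 46.0 % turned. That flask kept 53.7 % of its starting material at 8.00 min, so 46.3 % had turned.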